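## The problem

The target is an unbranched C20 chain (C1 = lactone carbonyl, C20 = terminal methyl). Its C1–C5 end is a 4-hydroxy-5,6-dihydropyran-2-one, ring atoms O5, C1, C2, C3, C4, C5, which is the enol form of a β-keto-δ-lactone. The rest is an acyclic triol (C7, C9, C11) ending in a nonyl group. There are four stereocentres, all carbinol carbons in 1,3-relationships: C5 (R), C7 (R), C9 (S), C11 (S), with C5/C7 syn, C7/C9 anti and C9/C11 syn. Neighbouring centres can relay configuration: a C11 hydroxyl can direct a syn reduction at C9, and the C9 oxygen can steer a nucleophile onto a C7 aldehyde in the anti sense. C5 is different, because its hydroxyl must be the only free one when the ring is closed, so it is best set by a catalyst after O7 has been capped. The enolised β-keto lactone is the fragile part: it is a vinylogous acid that opens and decarboxylates under aqueous base, and C2 is a 1,3-dicarbonyl nucleophile that condenses with aldehydes. The β-oxygenated carbonyl intermediates on the way can undergo retro-aldol cleavage and β-elimination. The lactone should therefore be made late, and the final deprotection must be mild and release no electrophile. The feature that allows this is that O5–C1–C2 is an acetate unit carried on the C5 oxygen while C3 is an acyl carbon bonded to C4. If C3 is an ester and O5 carries a haloacetate, the C2–C3 bond can be made by an intramolecular Claisen (Dieckmann) condensation that closes the ring without touching the C5–O bond.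

## Retrosynthesis

**Protecting groups, 17 from 16.** No skeletal bond is cut. In 16, O7 is a tert-butyldimethylsilyl ether and O9/O11 (syn) are an isopropylidene acetal. This pair is preferred to an arylidene acetal or benzyl ethers: both groups fall in one acidic fluoride treatment, the fragments released are not electrophiles towards C2, and no hydrogenolysis is needed next to the enol double bond. The forward step only has to spare the lactone.

**C2–C3, 16 from 14.** The ring is opened between C2 and C3, giving the acyclic methyl ester 14 with a bromoacetate on O5. The neighbouring cut, O5–C1 (lactonisation of a δ-hydroxy-β-keto ester), would require the 1,3-dicarbonyl to be carried in open form. The C2–C3 cut instead leaves a plain β-acyloxy ester that can be purified and stored. The C–Br bond fixes where the enolate forms. The forward reaction must form the enolate at C2 only and acylate intramolecularly.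

**O5–C1, 14 from 12 and 13.** An ester bond is cut to the β-hydroxy ester 12 and bromoacetyl bromide 13. The only demand is that O5 be the sole free hydroxyl, which the earlier order of events secures.

**C5–H, 12 from 11.** The C5 carbinol is traced to the β-keto ester 11. A hydroxyl-directed syn reduction from a free O7 would also give the correct C5, but it would leave O5 and O7 as an undifferentiated diol. Silylating O7 first and reducing with a chiral catalyst gives O5 already differentiated. The forward step needs catalyst control over a remote stereocentre and tolerance of the acetal and silyl ether.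

**C6–C7, 11 from 10, and 10 from 7 and 8.** After removing the silyl group, the C6–C7 bond is cut to the aldehyde 7 (C7–C20) and the four-carbon bis-silyl dienolate 8 (C3–C6). Compared with two-carbon iterations at C4–C5 or C5–C6, this single vinylogous aldol delivers the C7 carbinol, the C5 ketone and the C3 methyl ester together. The forward reaction must add anti to the C9 oxygen.

**C9–H and redox, 7 from 6, 5 and 3.** The aldehyde comes from the tert-butyl ester 6, and the acetonide from the syn diol 5. The C9 carbinol comes from the δ-hydroxy-β-keto ester 3 by a reduction directed by the C11 hydroxyl. The precursor has a single stereocentre.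

**C8–C9 and C11–H, 3 from 2 and 2 from 1.** The C8–C9 bond is cut as a Claisen condensation of the β-hydroxy ester 2 with an acetate enolate. The C11 carbinol is traced to the commercial β-keto ester 1 by asymmetric hydrogenation. The whole chain therefore rests on 1, 8, 13 and two acetate-level reagents.

## Roads not taken

**Alternative 1:** The cut is at C8–C9 and C9–C10, with C9 as an acyl-anion linchpin. The lithiated silyl dithiane A2 would open the nonyl epoxide A3. The alkoxide would trigger a 1,4-Brook shift and the new dithiane anion would open the allyl epoxide A4, giving A1 (C4–C20) in one flask.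
- Merits: three components are joined in one operation. C7 and C11 come with secure configuration from resolved epoxides. O11 emerges silylated and O7 free, so they are already differentiated.
- Weak points for this target: no ring is formed and C9 remains a masked ketone. The thioacetal must be removed and C9 set by an anti reduction directed from O7. C5 is still an alkene carbon, so the alkene must be cleaved and C3–C4 and the C5 carbinol added by a further asymmetric step. The β-keto lactone would still have to be closed, most likely in the way chosen here.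
- Comparison: this road is more convergent and fixes C7 more securely than the chosen plan, which relies on substrate induction at C7. Against that, the chosen plan sets C11 and C5 by catalytic hydrogenation, needs no thioacetal hydrolysis next to silyl ethers, wastes no half of a resolved epoxide, and brings in C3–C6 with the β-keto ester already in place.

**Alternative 2:** The cut is at C3–C4 and C6–C7 in the sense of a [4+3] cycloaddition. An oxyallyl cation from A6 and Zn–Cu couple would add across A7 to give the meso oxabicycle A5 after debromination. Its ketone is C5, its bridgeheads are C3 and C7, and its alkene carbons would become C2 and C8.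
- Merits: the materials are very cheap, the bicycle is rigid, the C5 ketone can be reduced with high facial control, and the C5/C7 relationship is fixed by the ring.
- Weak points: A5 is meso and needs a desymmetrisation to give one enantiomer. The bridging oxygen is correct at C7 but sits on C3, where the target has a carbonyl, so the template must be opened at C3–O and C3 re-oxidised. The two alkene-derived termini must be told apart. Nothing of C9–C20 or its two stereocentres is addressed.
- Comparison: it wins only on material cost and on the rigid control of one stereo pair. The chosen plan reaches the same C3–C7 segment by one C–C bond formation on an acyclic substrate with every carbon at its final oxidation level.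

**Alternative 3:** The cut is at O–C7, by 1,3-transposition of an allylic alcohol. Re2O7 would shuttle the hydroxyl of A9 between C9 and C7 through a [3,3] shift on rhenium. The acetal donor A10 would trap the C5,C7-syn diol as the all-cis acetal A8 (C3–C9), which keeps a vinyl group at C8–C9.
- Merits: one stereocentre (C5) sets C7 under thermodynamic control in a catalytic step, without a chiral reagent and with the C3 ester already present.
- Weak points: O5 and O7 end in the same acetal, whereas ring closure needs O5 alone free, so extra steps are needed to separate them. The arylidene acetal must later be hydrolysed in the presence of the nucleophilic C2, or hydrogenolysed next to the enol. The C7/C9 relationship is anti, so the syn-selective relay cannot be repeated for C9. The C9–C20 half remains to be built.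
- Comparison: for the C5/C7 pair this relay is more economical in stereocontrol than the chosen plan, which uses two separate controlling elements (substrate induction at C7 and a catalyst at C5). What the chosen plan sets against it is that O7 is silylated before the C5 carbinol exists, so O5 is already differentiated for the Dieckmann closure.

Key step: step 10

Remark: atom labels C1–C20 are those of the target chain and are used for every intermediate. The target is treated as the enol (4-hydroxy) tautomer. Compounds 1, 8 and 13 are taken as catalogue chemicals.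

## Route

Step 1
Reactants: 1 methyl 3-oxododecanoate
Product: 2 methyl (3S)-3-hydroxydodecanoate
Conditions: RuCl2[(S)-BINAP] (0.2 mol %), H2 (10 atm), MeOH, 50 °C
Reagents that add atoms: none
Why: Noyori asymmetric hydrogenation of a β-keto ester; the (S)-BINAP catalyst delivers hydrogen to the ketone face that gives the (3S)-carbinol, which is C11 of the target.

Step 2
Reactants: 2 methyl (3S)-3-hydroxydodecanoate
Product: 3 tert-butyl (5S)-5-hydroxy-3-oxotetradecanoate
Conditions: t-BuOAc, LiN(iPr)2 (3.5 equiv each), THF, −78 °C; add 2, −78 → −30 °C; aq NH4Cl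
Reagents that add atoms: tert-butyl acetate (as its lithium enolate), CC(=O)OC(C)(C)C
Why: Crossed Claisen condensation of a β-hydroxy ester with excess acetate enolate, forming C8–C9; the alkoxide of 2 and then the enolate of 3 protect against retro-aldol and over-addition, and the tert-butyl ester cannot self-condense or lactonise.

Step 3
Reactants: 3 tert-butyl (5S)-5-hydroxy-3-oxotetradecanoate
Product: 5 tert-butyl (3S,5S)-3,5-dihydroxytetradecanoate, via boron chelate 4 (not isolated)
Conditions: Et2BOMe, THF/MeOH (4:1), −78 °C; NaBH4, −78 °C; AcOH, then MeOH co-evaporation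
Reagents that add atoms: none
Why: Narasaka–Prasad reduction; the C11 oxygen and the C9 ketone are held in the six-membered chelate 4 and external hydride adds to its open face, which should give the 1,3-syn diol and so sets C9 (S) from C11.

Step 4
Reactants: 5 tert-butyl (3S,5S)-3,5-dihydroxytetradecanoate
Product: 6 tert-butyl 2-[(4S,6S)-2,2-dimethyl-6-nonyl-1,3-dioxan-4-yl]acetate
Conditions: Me2C(OMe)2, camphorsulfonic acid (cat.), acetone, rt
Reagents that add atoms: 2,2-dimethoxypropane, COC(C)(C)OC
Why: Acid-catalysed transacetalisation; a syn-1,3-diol gives a chair dioxane with both substituents equatorial, and the tert-butyl ester tolerates the catalytic acid.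

Step 5
Reactants: 6 tert-butyl 2-[(4S,6S)-2,2-dimethyl-6-nonyl-1,3-dioxan-4-yl]acetate
Product: 7 2-[(4S,6S)-2,2-dimethyl-6-nonyl-1,3-dioxan-4-yl]acetaldehyde
Conditions: iBu2AlH (1.1 equiv), CH2Cl2, −78 °C; aq potassium sodium tartrate
Reagents that add atoms: none
Why: Partial reduction of an ester; the hindered tert-butoxy aluminium hemiacetal, chelated by the β-acetal oxygen, should persist at −78 °C and release the aldehyde only on work-up.

Step 6
Reactants: 7 2-[(4S,6S)-2,2-dimethyl-6-nonyl-1,3-dioxan-4-yl]acetaldehyde; 8 1-methoxy-1,3-bis(trimethylsilyloxy)buta-1,3-diene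
Product: 10 methyl (5R)-6-[(4R,6S)-2,2-dimethyl-6-nonyl-1,3-dioxan-4-yl]-5-hydroxy-3-oxohexanoate, via silyl enol ether 9 (not isolated)
Conditions: BF3·OEt2 (1.1 equiv), CH2Cl2, −78 °C; aq NaHCO3; then 10% aq citric acid, THF, 0 °C
Reagents that add atoms: none
Why: Vinylogous Mukaiyama aldol forming C6–C7; the terminal carbon of 8 adds to the BF3-activated aldehyde through an open transition state in which the C9 oxygen opposes the carbonyl dipole, which should favour 1,3-anti attack and give C7 (R). Mild acid then hydrolyses 9 to the β-keto ester, so C3–C6 arrive with the C5 ketone and C3 methyl ester in place.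

Step 7
Reactants: 10 methyl (5R)-6-[(4R,6S)-2,2-dimethyl-6-nonyl-1,3-dioxan-4-yl]-5-hydroxy-3-oxohexanoate
Product: 11 methyl (5R)-5-[tert-butyl(dimethyl)silyl]oxy-6-[(4S,6S)-2,2-dimethyl-6-nonyl-1,3-dioxan-4-yl]-3-oxohexanoate
Conditions: TBSCl, imidazole, DMF, rt
Reagents that add atoms: tert-butyldimethylsilyl chloride, CC(C)(C)[Si](C)(C)Cl
Why: Silylation of a secondary alcohol under weakly basic conditions that should not enolise the β-keto ester enough to cause lactonisation or retro-aldol; capping O7 now is what later leaves O5 as the only free hydroxyl.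

Step 8
Reactants: 11 methyl (5R)-5-[tert-butyl(dimethyl)silyl]oxy-6-[(4S,6S)-2,2-dimethyl-6-nonyl-1,3-dioxan-4-yl]-3-oxohexanoate
Product: 12 methyl (3R,5S)-5-[tert-butyl(dimethyl)silyl]oxy-6-[(4S,6S)-2,2-dimethyl-6-nonyl-1,3-dioxan-4-yl]-3-hydroxyhexanoate
Conditions: RuCl2[(R)-BINAP] (1 mol %), H2 (5 atm), MeOH, 40 °C
Reagents that add atoms: none
Why: Noyori asymmetric hydrogenation; the (R)-BINAP catalyst gives the (3R)-β-hydroxy ester as with simple 3-oxoalkanoates, setting C5 (R) by catalyst control that should override the remote C7 centre. The 5S label of 12 reflects only a change in substituent priority at C7.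

Step 9
Reactants: 12 methyl (3R,5S)-5-[tert-butyl(dimethyl)silyl]oxy-6-[(4S,6S)-2,2-dimethyl-6-nonyl-1,3-dioxan-4-yl]-3-hydroxyhexanoate; 13 bromoacetyl bromide
Product: 14 methyl (3R,5R)-3-(2-bromoacetoxy)-5-[tert-butyl(dimethyl)silyl]oxy-6-[(4S,6S)-2,2-dimethyl-6-nonyl-1,3-dioxan-4-yl]hexanoate
Conditions: pyridine, CH2Cl2, −20 → 0 °C
Reagents that add atoms: none
Why: O-Acylation of the only free hydroxyl with an acyl bromide; the low temperature and weak base avoid β-elimination of the new ester and displacement of bromide.

Step 10
Reactants: 14 methyl (3R,5R)-3-(2-bromoacetoxy)-5-[tert-butyl(dimethyl)silyl]oxy-6-[(4S,6S)-2,2-dimethyl-6-nonyl-1,3-dioxan-4-yl]hexanoate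
Product: 16 (6R)-6-{(2R)-2-[tert-butyl(dimethyl)silyl]oxy-3-[(4S,6S)-2,2-dimethyl-6-nonyl-1,3-dioxan-4-yl]propyl}-4-hydroxy-5,6-dihydro-2H-pyran-2-one, via magnesium enolate 15 (not isolated)
Conditions: t-BuMgCl (3 equiv), THF, 60 °C, slow addition of 14 (high dilution); 10% aq citric acid, 0 °C
Reagents that add atoms: none
Why: Bromine–magnesium exchange on the α-bromo ester should be faster than deprotonation, so the magnesium enolate 15 forms at C2 and nowhere else. C2 then adds to the C3 methyl ester carbonyl, the tetrahedral intermediate loses methoxide, and the β-keto lactone is immediately deprotonated to its magnesium 1,3-dicarbonyl enolate, which pulls the Claisen equilibrium forward; citric acid returns the enol 16. The closest known reaction type is the Dieckmann-type (intramolecular Reformatsky–Claisen) cyclisation of 3-(2-bromoacyloxy)alkanoates to 3,6-disubstituted 4-hydroxy-5,6-dihydropyran-2-ones with t-BuMgCl or zinc. One ring is closed (O5, C1, C2, C3, C4, C5), six-membered, in the 6-exo-trig mode with the attacked C=O outside the ring. No stereocentre is created; C5 is retained because its C–O bond is never broken, and the silyl ether and acetal at C7, C9 and C11 should be inert to the Grignard reagent. The step needs enolate formation at C2 rather than C4, which the C–Br bond secures, and intramolecular rather than intermolecular acylation, which the six-membered transition state and slow addition secure. Deprotonation at C4 would lead to β-elimination of the acyloxy group; the hindered Grignard reagent and the fast exchange should keep this minor.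

Step 11
Reactants: 16 (6R)-6-{(2R)-2-[tert-butyl(dimethyl)silyl]oxy-3-[(4S,6S)-2,2-dimethyl-6-nonyl-1,3-dioxan-4-yl]propyl}-4-hydroxy-5,6-dihydro-2H-pyran-2-one
Product: 17 (6R)-4-hydroxy-6-[(2R,4S,6S)-2,4,6-trihydroxypentadecyl]-5,6-dihydro-2H-pyran-2-one
Conditions: 48% aq HF, MeCN, 0 °C → rt
Reagents that add atoms: none
Why: Acidic fluoride cleaves the secondary silyl ether and hydrolyses the acetonide in one operation; the vinylogous-acid lactone is stable to aqueous acid at this temperature, and neither fragment released reacts with C2.

## Compound list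

1 | methyl 3-oxododecanoate | CCCCCCCCCC(=O)CC(=O)OC | starting material
2 | methyl (3S)-3-hydroxydodecanoate | CCCCCCCCC[C@H](O)CC(=O)OC | intermediate
3 | tert-butyl (5S)-5-hydroxy-3-oxotetradecanoate | CCCCCCCCC[C@H](O)CC(=O)CC(=O)OC(C)(C)C | intermediate
4 | tert-butyl (5S)-5-(diethylboranyloxy)-3-oxotetradecanoate (boron chelate) | CCCCCCCCC[C@H](OB(CC)CC)CC(=O)CC(=O)OC(C)(C)C | intermediate (not isolated)
5 | tert-butyl (3S,5S)-3,5-dihydroxytetradecanoate | CCCCCCCCC[C@H](O)C[C@H](O)CC(=O)OC(C)(C)C | intermediate
6 | tert-butyl 2-[(4S,6S)-2,2-dimethyl-6-nonyl-1,3-dioxan-4-yl]acetate | CCCCCCCCC[C@H]1C[C@@H](CC(=O)OC(C)(C)C)OC(C)(C)O1 | intermediate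
7 | 2-[(4S,6S)-2,2-dimethyl-6-nonyl-1,3-dioxan-4-yl]acetaldehyde | CCCCCCCCC[C@H]1C[C@@H](CC=O)OC(C)(C)O1 | intermediate
8 | 1-methoxy-1,3-bis(trimethylsilyloxy)buta-1,3-diene | COC(O[Si](C)(C)C)=CC(=C)O[Si](C)(C)C | starting material
9 | methyl (5R)-6-[(4R,6S)-2,2-dimethyl-6-nonyl-1,3-dioxan-4-yl]-5-hydroxy-3-(trimethylsilyloxy)hex-2-enoate (C2=C3 geometry not defined) | CCCCCCCCC[C@H]1C[C@@H](C[C@@H](O)CC(O[Si](C)(C)C)=CC(=O)OC)OC(C)(C)O1 | intermediate (not isolated)
10 | methyl (5R)-6-[(4R,6S)-2,2-dimethyl-6-nonyl-1,3-dioxan-4-yl]-5-hydroxy-3-oxohexanoate | CCCCCCCCC[C@H]1C[C@@H](C[C@@H](O)CC(=O)CC(=O)OC)OC(C)(C)O1 | intermediate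
11 | methyl (5R)-5-[tert-butyl(dimethyl)silyl]oxy-6-[(4S,6S)-2,2-dimethyl-6-nonyl-1,3-dioxan-4-yl]-3-oxohexanoate | CCCCCCCCC[C@H]1C[C@@H](C[C@@H](O[Si](C)(C)C(C)(C)C)CC(=O)CC(=O)OC)OC(C)(C)O1 | intermediate
12 | methyl (3R,5S)-5-[tert-butyl(dimethyl)silyl]oxy-6-[(4S,6S)-2,2-dimethyl-6-nonyl-1,3-dioxan-4-yl]-3-hydroxyhexanoate | CCCCCCCCC[C@H]1C[C@@H](C[C@@H](O[Si](C)(C)C(C)(C)C)C[C@@H](O)CC(=O)OC)OC(C)(C)O1 | intermediate
13 | bromoacetyl bromide | BrCC(Br)=O | starting material
14 | methyl (3R,5R)-3-(2-bromoacetoxy)-5-[tert-butyl(dimethyl)silyl]oxy-6-[(4S,6S)-2,2-dimethyl-6-nonyl-1,3-dioxan-4-yl]hexanoate | CCCCCCCCC[C@H]1C[C@@H](C[C@@H](O[Si](C)(C)C(C)(C)C)C[C@@H](OC(=O)CBr)CC(=O)OC)OC(C)(C)O1 | intermediate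
15 | chloromagnesium ester enolate of 14 (O5–C1(OMgCl)=C2H2; stereocentres as in 14) | CCCCCCCCC[C@H]1C[C@@H](C[C@@H](O[Si](C)(C)C(C)(C)C)C[C@@H](OC(=C)O[Mg]Cl)CC(=O)OC)OC(C)(C)O1 | intermediate (not isolated)
16 | (6R)-6-{(2R)-2-[tert-butyl(dimethyl)silyl]oxy-3-[(4S,6S)-2,2-dimethyl-6-nonyl-1,3-dioxan-4-yl]propyl}-4-hydroxy-5,6-dihydro-2H-pyran-2-one | CCCCCCCCC[C@H]1C[C@@H](C[C@@H](O[Si](C)(C)C(C)(C)C)C[C@@H]2CC(O)=CC(=O)O2)OC(C)(C)O1 | intermediate
17 | (6R)-4-hydroxy-6-[(2R,4S,6S)-2,4,6-trihydroxypentadecyl]-5,6-dihydro-2H-pyran-2-one | CCCCCCCCC[C@H](O)C[C@H](O)C[C@@H](O)C[C@@H]1CC(O)=CC(=O)O1 | target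

## Step count and risks

Total: 11 steps. Longest linear sequence: 11 steps (1 to 17); the route is fully linear.

**Step 10 (key step).** The most likely failure is a base pathway competing with bromine–magnesium exchange: deprotonation at C4 followed by β-elimination of the acyloxy group, or protonation of the enolate before it cyclises, which would leave a simple acetate. Intermolecular Claisen condensation is the second concern if the enolate accumulates. Fallback: from 12, a crossed Claisen condensation with the lithium enolate of tert-butyl acetate (as in step 2) would form C2–C3 first, giving tert-butyl (5R,7S)-7-[tert-butyl(dimethyl)silyl]oxy-8-[(4S,6S)-2,2-dimethyl-6-nonyl-1,3-dioxan-4-yl]-5-hydroxy-3-oxooctanoate F1. Heating this in toluene should generate the acylketene with loss of tert-butanol, and the C5 hydroxyl should trap it to close O5–C1, returning to the route at 16. This reverses the order of the two ring bonds and gives up the Dieckmann closure, but uses only known chemistry.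

**Step 6.** Facial selectivity at C7 may be incomplete, because induction from an acetal oxygen through an open transition state is weaker than reagent control. The Lewis acid may also open the acetonide, and 10 may lactonise through O7. Fallback: from 7, a Brown allylation with the allylborane made from (−)-Ipc2BOMe and allylmagnesium bromide would set C7 by reagent control, giving (2S)-1-[(4R,6S)-2,2-dimethyl-6-nonyl-1,3-dioxan-4-yl]pent-4-en-2-ol F2. Silylation (TBSCl, imidazole) would give tert-butyl-dimethyl-{[(2S)-1-[(4S,6S)-2,2-dimethyl-6-nonyl-1,3-dioxan-4-yl]pent-4-en-2-yl]oxy}silane F3. Ozonolysis with PPh3 work-up would give (3R)-3-[tert-butyl(dimethyl)silyl]oxy-4-[(4S,6S)-2,2-dimethyl-6-nonyl-1,3-dioxan-4-yl]butanal F4. Roskamp homologation with methyl diazoacetate and SnCl2 would then return to the route at 11.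

**Step 8.** Acid traces from the ruthenium chloride precatalyst in warm methanol may remove the silyl ether or the acetonide; a freed O7 would then lactonise onto C3. A mismatch with the C7 centre could also erode catalyst control. Fallback: from 11, reduction with NaBH4 in MeOH at −20 °C would give 12 together with its C5 epimer, methyl (3S,5S)-5-[tert-butyl(dimethyl)silyl]oxy-6-[(4S,6S)-2,2-dimethyl-6-nonyl-1,3-dioxan-4-yl]-3-hydroxyhexanoate F5. After separation, 12 would continue through step 9, and the epimer would be esterified under Mitsunobu conditions (bromoacetic acid, PPh3, diisopropyl azodicarboxylate) with inversion at C5, returning to the route at 14. Both epimers are thus used.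

**Step 5.** Partial reduction of a tert-butyl ester may stall or run on to the primary alcohol if the aluminium hemiacetal collapses before the quench. Fallback: from 6, full reduction with LiAlH4 in THF would give 2-[(4R,6S)-2,2-dimethyl-6-nonyl-1,3-dioxan-4-yl]ethan-1-ol F6, and Dess–Martin oxidation would return to the route at 7.

## Further compounds

F1 | step 10 | tert-butyl (5R,7S)-7-[tert-butyl(dimethyl)silyl]oxy-8-[(4S,6S)-2,2-dimethyl-6-nonyl-1,3-dioxan-4-yl]-5-hydroxy-3-oxooctanoate | CCCCCCCCC[C@H]1C[C@@H](C[C@@H](O[Si](C)(C)C(C)(C)C)C[C@@H](O)CC(=O)CC(=O)OC(C)(C)C)OC(C)(C)O1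
F2 | step 6 | (2S)-1-[(4R,6S)-2,2-dimethyl-6-nonyl-1,3-dioxan-4-yl]pent-4-en-2-ol | CCCCCCCCC[C@H]1C[C@@H](C[C@@H](O)CC=C)OC(C)(C)O1
F3 | step 6 | tert-butyl-dimethyl-{[(2S)-1-[(4S,6S)-2,2-dimethyl-6-nonyl-1,3-dioxan-4-yl]pent-4-en-2-yl]oxy}silane | CCCCCCCCC[C@H]1C[C@@H](C[C@@H](O[Si](C)(C)C(C)(C)C)CC=C)OC(C)(C)O1
F4 | step 6 | (3R)-3-[tert-butyl(dimethyl)silyl]oxy-4-[(4S,6S)-2,2-dimethyl-6-nonyl-1,3-dioxan-4-yl]butanal | CCCCCCCCC[C@H]1C[C@@H](C[C@@H](O[Si](C)(C)C(C)(C)C)CC=O)OC(C)(C)O1
F5 | step 8 | methyl (3S,5S)-5-[tert-butyl(dimethyl)silyl]oxy-6-[(4S,6S)-2,2-dimethyl-6-nonyl-1,3-dioxan-4-yl]-3-hydroxyhexanoate | CCCCCCCCC[C@H]1C[C@@H](C[C@@H](O[Si](C)(C)C(C)(C)C)C[C@H](O)CC(=O)OC)OC(C)(C)O1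
F6 | step 5 | 2-[(4R,6S)-2,2-dimethyl-6-nonyl-1,3-dioxan-4-yl]ethan-1-ol | CCCCCCCCC[C@H]1C[C@@H](CCO)OC(C)(C)O1
A1 | alternative 1 | (2S)-1-{2-[(2S)-2-(tert-butyldimethylsilyloxy)undecyl]-1,3-dithian-2-yl}pent-4-en-2-ol | CCCCCCCCC[C@H](O[Si](C)(C)C(C)(C)C)CC1(SCCCS1)C[C@@H](O)CC=C
A2 | alternative 1 | 2-(tert-butyldimethylsilyl)-1,3-dithiane | CC(C)(C)[Si](C)(C)C1SCCCS1
A3 | alternative 1 | (S)-2-nonyloxirane | CCCCCCCCC[C@H]1CO1
A4 | alternative 1 | (S)-2-allyloxirane | C=CC[C@H]1CO1
A5 | alternative 2 | 8-oxabicyclo[3.2.1]oct-6-en-3-one (meso) | O=C1C[C@H]2C=C[C@@H](C1)O2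
A6 | alternative 2 | 1,1,3,3-tetrabromopropan-2-one | BrC(Br)C(=O)C(Br)Br
A7 | alternative 2 | furan | c1ccoc1
A8 | alternative 3 | ethyl 2-[(2S,4R,6S)-2-phenyl-6-vinyl-1,3-dioxan-4-yl]acetate (all-cis) | CCOC(=O)C[C@H]1C[C@@H](C=C)O[C@@H](c2ccccc2)O1
A9 | alternative 3 | ethyl (3R,5E)-3,7-dihydroxyhept-5-enoate | CCOC(=O)C[C@H](O)C/C=C/CO
A10 | alternative 3 | benzaldehyde dimethyl acetal | COC(OC)c1ccccc1
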